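**Strategy.** The target is a pseudo-dimer whose halves differ only at the acetoxy carbon (C10 axial, C10' equatorial), so each half is made by its own epoxide-initiated cyclization and the halves are joined by an HWE olefination (C11=C12). The right half (rings C, D) arises in one cascade ending in a lactone; the left cyclohexane (ring B) is closed after coupling. The key step exploits the O–C2(CH3)2–C3(=O) unit of the left oxepane (ring A: O, C2–C7): the C7 hydroxyl opens a C2–C3 epoxide at its tertiary carbon (7-endo), forming ring A and the C3 oxygen in one operation. Its precursor already holds rings B, C and D and carries an epoxidized prenyl chain on C6.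

Key step: step 14

Remark on numbering and assumptions: squalene-type numbering is used, C2–C12 for the left half and C2'–C12' for the right half. Ring A is the left oxepane, ring B the left cyclohexane, ring C the right cyclohexane, ring D the right oxepane. The target is (6S,7S,10R,11S,6'S,7'S,10'S,11'S). Both enantiomers of the fructose-derived Shi ketone, (2E,6E)-farnesyl chloride, geraniol and dimethyl (2-oxopropyl)phosphonate are taken as purchasable.

**Right half**

Step 1
Reactants: 1 (2E,6E)-farnesyl chloride
Product: 3 (3E,7E)-homofarnesic acid, via farnesylbarium chloride 2 (not isolated)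
Conditions: BaI2, lithium biphenylide, THF, rt; then 1, −78 °C; CO2, −78 °C; aq HCl work-up
Reagents that add atoms: carbon dioxide, O=C=O
Why: Allylbarium carboxylation, in which the allylbarium reagent keeps its geometry at −78 °C and is carboxylated at the α-carbon, so the E-alkene (later C10'=C11') is kept, the new carboxyl carbon becomes C12 and no stereocenter is formed.

Step 2
Reactants: 3 (3E,7E)-homofarnesic acid
Product: 4 methyl (3E,7E)-homofarnesoate
Conditions: TMSCHN2, MeOH/PhMe, 0 °C
Reagents that add atoms: (trimethylsilyl)diazomethane, C[Si](C)(C)C=[N+]=[N-]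
Why: Diazoalkane esterification under neutral conditions, which avoids migration of the β,γ-double bond into conjugation and installs the electron-withdrawing CH2CO2CH3 group that should slow epoxidation of the adjacent alkene in step 3.

Step 3
Reactants: 4 methyl (3E,7E)-homofarnesoate
Product: 5 methyl (3E,7S,8S,11S)-7,8:11,12-diepoxy-4,8,12-trimethyltridec-3-enoate
Conditions: L-fructose-derived Shi ketone (0.6 equiv), KHSO5, K2CO3, Bu4NHSO4, MeCN/CH2(OMe)2/aq borate buffer (pH 10.5), 0 °C
Reagents that add atoms: potassium peroxymonosulfate (KHSO5), [K+].[O-]S(=O)(=O)OO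
Why: Shi asymmetric epoxidation, in which the chiral dioxirane should epoxidize the two electron-rich trisubstituted alkenes and spare the alkene deactivated by the allylic CH2CO2CH3 group, the catalyst setting C3', C6' and C7' (all S).

Step 4
Reactants: 5 diepoxy ester
Product: 6 right-half tricyclic lactone (rings C and D, trans-fused γ-lactone from C10'–O to C12, C3'–OSiEt3)
Conditions: Et3SiOTf (1.2 equiv), 2,6-di-tert-butyl-4-methylpyridine, CH2Cl2, −78 °C
Reagents that add atoms: triethylsilyl trifluoromethanesulfonate, CC[Si](CC)(CC)OS(=O)(=O)C(F)(F)F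
Why: Silyl-triflate-promoted epoxide-opening cascade (tandem oxa- and carbacyclization with lactone termination), in which the silylated terminal epoxide is opened at tertiary C2' by the oxygen of the 6',7'-epoxide, the epoxonium ion is opened at C6' with inversion by the E-alkene through a chair, and the C10' cation is trapped anti by the ester carbonyl with loss of its methyl group, so that the epoxide configurations and the alkene geometry set C6', C7', C11' and the equatorial C10'–O bond (10'S).

Step 5
Reactants: 6 tricyclic lactone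
Product: 7 lactol of 6 (anomer mixture)
Conditions: i-Bu2AlH (1.1 equiv), CH2Cl2, −78 °C
Reagents that add atoms: none
Why: Partial hydride reduction of a lactone to a lactol at low temperature, which leaves the silyl ether and all ring stereocenters untouched and creates only an anomeric center whose configuration is irrelevant.

**Left half**

Step 6
Reactants: 8 geraniol
Product: 9 (2S,3S)-2,3-epoxygeraniol
Conditions: Ti(OiPr)4 (5 mol%), L-(+)-diethyl tartrate (6 mol%), t-BuOOH, 4 Å molecular sieves, CH2Cl2, −20 °C
Reagents that add atoms: tert-butyl hydroperoxide, CC(C)(C)OO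
Why: Sharpless asymmetric epoxidation, in which the titanium tartrate catalyst delivers oxygen to one face of the allylic alkene only, setting the future C6 and C7 (both S) while the remote prenyl alkene does not react.

Step 7
Reactants: 9 (2S,3S)-2,3-epoxygeraniol
Product: 10 epoxygeranyl iodide [(2R,3S)-2,3-epoxy-1-iodo-3,7-dimethyloct-6-ene]
Conditions: PPh3, I2, imidazole, Et2O/MeCN, 0 °C
Reagents that add atoms: iodine, II
Why: Appel-type iodination (displacement of an alkoxyphosphonium group by iodide) at the primary carbinol, which does not involve the epoxide stereocenters.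

Step 8
Reactants: 10 epoxygeranyl iodide; 11 dimethyl (2-oxopropyl)phosphonate
Product: 13 dimethyl [(5S,6S)-5,6-epoxy-6,10-dimethyl-2-oxoundec-9-en-1-yl]phosphonate, via phosphonate dianion 12 (not isolated)
Conditions: 11, NaH, THF, 0 °C; n-BuLi, 0 °C; then 10, −78 to 0 °C; aq NH4Cl
Reagents that add atoms: none
Why: γ-Alkylation of a β-ketophosphonate dianion, in which the more basic terminal carbanion should displace the primary iodide by SN2 faster than it opens the trisubstituted epoxide, forming the C8–C9 bond without touching a stereocenter.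

**Coupling and completion**

Step 9
Reactants: 7 lactol; 13 epoxy β-ketophosphonate
Product: 15 coupled (11E)-enone (C10 ketone, C11=C12, 6,7-epoxide, free C10'–OH), via hydroxy aldehyde 14 (not isolated)
Conditions: LiCl, i-Pr2NEt, MeCN, rt
Reagents that add atoms: none
Why: Horner–Wadsworth–Emmons olefination of the aldehyde tautomer of the lactol under mild LiCl/amine conditions, which joins the halves through the E-configured C11=C12 bond and is mild enough that the freed tertiary C10' alkoxide should not add back to the enone.

Step 10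
Reactants: 15 enone
Product: 16 (10Z)-triethylsilyl enol ether of 15
Conditions: RhCl(PPh3)3 (2 mol%), Et3SiH (1.3 equiv), PhMe, 50 °C
Reagents that add atoms: triethylsilane, CC[SiH](CC)CC
Why: Rhodium-catalysed 1,4-hydrosilylation of an enone, which puts hydride on C12 and silicon on oxygen and so gives regiospecifically the C10=C11 silyl enol ether that enolization of the saturated ketone could not provide, while the epoxide, the prenyl alkene and the hindered tertiary alcohol stay inert.

Step 11
Reactants: 16 silyl enol ether
Product: 18 ring-B ketone triol (6S,7S,11S), via tris(triethylsilyl) ether 17 (not isolated)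
Conditions: Et3SiOTf (1.3 equiv), 2,6-di-tert-butyl-4-methylpyridine, CH2Cl2, −78 °C; then Bu4NF, THF, 0 °C to rt
Reagents that add atoms: none
Why: Lewis-acid-promoted intramolecular opening of an epoxide by a silyl enol ether (Mukaiyama-type alkylation, 6-endo at the tertiary epoxide carbon), in which C11 attacks C6 anti to the leaving oxygen through a chair so that C6 is set by inversion and C7 is retained, and the basic fluoride work-up removes the silyl groups and equilibrates C11 to the equatorial (S) configuration.

Step 12
Reactants: 18 ketone triol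
Product: 19 tetraol with (10R)-methyl carbinol
Conditions: MeMgBr (6 equiv), THF, −20 to 0 °C
Reagents that add atoms: methylmagnesium bromide, C[Mg]Br
Why: Grignard addition to a cyclohexanone, in which the axial trajectory is blocked by the syn-axial C6 methyl group, so methyl should enter equatorially and give the axial C10 hydroxyl (10R), the configuration opposite to that of C10'.

Step 13
Reactants: 19 tetraol
Product: 20 (3S)-2,3-epoxide of 19
Conditions: L-fructose-derived Shi ketone (0.3 equiv), KHSO5, K2CO3, Bu4NHSO4, MeCN/CH2(OMe)2/aq borate buffer (pH 10.5), 0 °C; buffered work-up, used crude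
Reagents that add atoms: potassium peroxymonosulfate (KHSO5), [K+].[O-]S(=O)(=O)OO
Why: Shi asymmetric epoxidation of the only alkene left (C2=C3), the catalyst setting C3 as S, a configuration that can be chosen freely because C3 ends as a ketone.

Step 14
Reactants: 20 epoxy tetraol
Product: 21 bis-oxepane tetraol (rings A–D; C3 and C3' secondary alcohols, C10 and C10' tertiary alcohols)
Conditions: camphorsulfonic acid (10 mol%), CH2Cl2/(CF3)2CHOH (4:1), −20 to 0 °C
Reagents that add atoms: none
Why: Acid-promoted intramolecular epoxide opening by a hydroxyl group: the protonated or hydrogen-bonded epoxide develops positive charge at the gem-dimethyl carbon C2, and the equatorial C7 hydroxyl attacks C2 with cleavage of the C2–O(epoxide) bond. The closest known reaction type is the acid-catalysed 7-endo cyclization of hydroxy trisubstituted epoxides that gives 2,2-dialkyloxepan-3-ols. Ring A (O, C2, C3, C4, C5, C6, C7) is closed in the 7-endo mode by the new O–C2 bond and is trans-fused to ring B because O on C7 and C5 on C6 are both equatorial; it is the last ring of the skeleton to form, rings B, C and D being in place. The only new stereocenter, C3 (S), keeps the epoxide configuration because its C–O bond is not broken, and C2 is not stereogenic. The step needs regioselectivity for C2 (7-endo) over C3 (6-exo), which should come from the tertiary, cation-stabilizing C2 in the ionizing fluoroalcohol medium and from the (3S)-epoxide, which would force the 2-hydroxypropan-2-yl group axial in the competing 6-exo chair. The two tertiary hydroxyls and the C3' hydroxyl cannot reach the epoxide, so no protecting group is needed.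

Step 15
Reactants: 21 bis-oxepane tetraol
Product: 22 3,3'-diketone diol
Conditions: Dess–Martin periodinane (3 equiv), NaHCO3, CH2Cl2, rt
Reagents that add atoms: none
Why: Dess–Martin oxidation of both secondary carbinols (C3 and C3') to ketones, which leaves the tertiary alcohols untouched and erases the auxiliary stereocenters at C3 and C3' as planned.

Step 16
Reactants: 22 diketone diol
Product: 23 CNP0325605.1
Conditions: Ac2O, DMAP, Et3N, PhMe, 60 °C
Reagents that add atoms: acetic anhydride, CC(=O)OC(C)=O
Why: DMAP-catalysed acylation of the two tertiary alcohols, now the only hydroxyls in the molecule, with forcing conditions for the axial C10 hydroxyl and no effect on any stereocenter.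

**Compound list**

1 | (2E,6E)-farnesyl chloride | ClC/C=C(\C)CC/C=C(\C)CCC=C(C)C | starting material
2 | (2E,6E)-farnesylbarium chloride | Cl[Ba]C/C=C(\C)CC/C=C(\C)CCC=C(C)C | intermediate
3 | (3E,7E)-homofarnesic acid [(3E,7E)-4,8,12-trimethyltrideca-3,7,11-trienoic acid] | OC(=O)C/C=C(\C)CC/C=C(\C)CCC=C(C)C | intermediate
4 | methyl (3E,7E)-homofarnesoate | COC(=O)C/C=C(\C)CC/C=C(\C)CCC=C(C)C | intermediate
5 | methyl (3E,7S,8S,11S)-7,8:11,12-diepoxy-4,8,12-trimethyltridec-3-enoate | COC(=O)C/C=C(\C)CC[C@@H]1O[C@@]1(C)CC[C@@H]1OC1(C)C | intermediate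
6 | right-half tricyclic lactone, (3'S,6'S,7'S,10'S,11'S): rings C and D trans-fused, γ-lactone C10'–O–C12(=O)–C12', C3'–OSiEt3 | O=C1C[C@H]2[C@]3(C)CC[C@H](O[Si](CC)(CC)CC)C(C)(C)O[C@H]3CC[C@]2(C)O1 | intermediate
7 | lactol of 6 (C12 hemiacetal, anomer mixture) | OC1C[C@H]2[C@]3(C)CC[C@H](O[Si](CC)(CC)CC)C(C)(C)O[C@H]3CC[C@]2(C)O1 | intermediate
8 | geraniol | OC/C=C(\C)CCC=C(C)C | starting material
9 | (2S,3S)-2,3-epoxygeraniol | OC[C@@H]1O[C@@]1(C)CCC=C(C)C | intermediate
10 | epoxygeranyl iodide, (2R,3S)-2,3-epoxy-1-iodo-3,7-dimethyloct-6-ene | IC[C@@H]1O[C@@]1(C)CCC=C(C)C | intermediate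
11 | dimethyl (2-oxopropyl)phosphonate | COP(=O)(OC)CC(C)=O | starting material
12 | 1,3-dianion of 11 (sodium lithium salt) | [Na+].[Li+].COP(=O)(OC)[CH-]C(=O)[CH2-] | intermediate
13 | dimethyl [(5S,6S)-5,6-epoxy-6,10-dimethyl-2-oxoundec-9-en-1-yl]phosphonate | COP(=O)(OC)CC(=O)CC[C@@H]1O[C@@]1(C)CCC=C(C)C | intermediate
14 | hydroxy aldehyde tautomer of 7 (C12 aldehyde, free C10'–OH) | O=CC[C@H]1[C@]2(C)CC[C@H](O[Si](CC)(CC)CC)C(C)(C)O[C@H]2CC[C@]1(C)O | intermediate
15 | coupled (11E)-enone: C10 ketone, C11=C12, (6S,7S)-epoxide, prenyl alkene; right half with C3'–OSiEt3 and C10'–OH | CC(C)=CCC[C@]1(C)O[C@H]1CCC(=O)/C=C/C[C@H]1[C@]2(C)CC[C@H](O[Si](CC)(CC)CC)C(C)(C)O[C@H]2CC[C@]1(C)O | intermediate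
16 | (10Z)-triethylsilyl enol ether of 15 (C10–OSiEt3, C10=C11) | CC(C)=CCC[C@]1(C)O[C@H]1CC/C(O[Si](CC)(CC)CC)=C/CC[C@H]1[C@]2(C)CC[C@H](O[Si](CC)(CC)CC)C(C)(C)O[C@H]2CC[C@]1(C)O | intermediate
17 | tris(triethylsilyl) ether of 18 (on O7, O3' and O10') | O=C1CC[C@H](O[Si](CC)(CC)CC)[C@@](C)(CCC=C(C)C)[C@@H]1CC[C@H]1[C@]2(C)CC[C@H](O[Si](CC)(CC)CC)C(C)(C)O[C@H]2CC[C@]1(C)O[Si](CC)(CC)CC | intermediate
18 | ring-B ketone triol, (6S,7S,11S): C10 ketone, C7–OH, C6 methyl and 4-methylpent-3-enyl, C11–CH2CH2–right half (C3'–OH, C10'–OH) | O=C1CC[C@H](O)[C@@](C)(CCC=C(C)C)[C@@H]1CC[C@H]1[C@]2(C)CC[C@H](O)C(C)(C)O[C@H]2CC[C@]1(C)O | intermediate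
19 | tetraol, (10R)-methyl carbinol of 18 (axial C10–OH) | O[C@]1(C)CC[C@H](O)[C@@](C)(CCC=C(C)C)[C@@H]1CC[C@H]1[C@]2(C)CC[C@H](O)C(C)(C)O[C@H]2CC[C@]1(C)O | intermediate
20 | (3S)-2,3-epoxide of 19 | O[C@]1(C)CC[C@H](O)[C@@](C)(CC[C@@H]3OC3(C)C)[C@@H]1CC[C@H]1[C@]2(C)CC[C@H](O)C(C)(C)O[C@H]2CC[C@]1(C)O | intermediate
21 | bis-oxepane tetraol (rings A–D; (3S)- and (3'S)-carbinols, C10 and C10' tertiary alcohols) | O[C@]1(C)CC[C@@H]2OC(C)(C)[C@@H](O)CC[C@@]2(C)[C@@H]1CC[C@H]1[C@]2(C)CC[C@H](O)C(C)(C)O[C@H]2CC[C@]1(C)O | intermediate
22 | 3,3'-diketone diol | O[C@]1(C)CC[C@@H]2OC(C)(C)C(=O)CC[C@@]2(C)[C@@H]1CC[C@H]1[C@]2(C)CCC(=O)C(C)(C)O[C@H]2CC[C@]1(C)O | intermediate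
23 | CNP0325605.1 | CC(=O)O[C@]1(C)CC[C@@H]2OC(C)(C)C(=O)CC[C@@]2(C)[C@@H]1CC[C@H]1[C@]2(C)CCC(=O)C(C)(C)O[C@H]2CC[C@]1(C)OC(C)=O | target

**Step count and risks**

Total steps: 16. Longest linear sequence: 13 steps (steps 1–5, then 9–16); the left-half branch (steps 6–8) joins at step 9.

Steps most likely to fail:

1. Step 14 (key step). The hydroxyl may attack the secondary epoxide carbon C3 instead (6-exo closure to a tetrahydropyran), or the epoxide may rearrange by hydride shift before it is trapped. The fallback keeps ring A as the last ring closed but replaces the epoxide by alkene π-activation, which has no SN2-type 6-exo channel. It sets out from 19: alkoxymercuration of the prenyl alkene with Hg(OCOCF3)2 in MeNO2 at −20 °C (Markovnikov, O7 to tertiary C2, mercury to C3), followed by brine, should give the organomercuric chloride F1. Oxidative demercuration (NaBH4, O2, DMF) should give the C3-epimeric oxepanol mixture F2, and Dess–Martin oxidation of F2 comes back to the route at 22.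

2. Step 4. The alkene bearing the CH2CO2CH3 group may be too weak a nucleophile to capture the epoxonium ion, or the C10' cation may lose a proton instead of lactonizing with loss of the methyl group. The fallback changes both the terminating group and the mode of activation. It sets out from 5: saponification (LiOH, THF/H2O) gives the diepoxy acid F3; a proton-triggered cyclization of the free acid in (CF3)2CHOH with Ph4PBF4, in which the carboxylic O–H itself terminates the cascade, should give the hydroxy lactone F4; silylation (Et3SiCl, imidazole, DMF) comes back at 6.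

3. Step 11. On the large, hydroxyl-bearing substrate the silyl enol ether may be lost by protodesilylation, or the activated epoxide may rearrange before the C6–C11 bond forms. The fallback closes ring B before the fragment coupling, on a small hydroxyl-free monomer. It sets out from 13, with 7 as partner: silylation (Et3SiCl, Et3N, DMAP) gives the silyl enol ether F5; Et3SiOTf-catalysed cyclization should give the cyclic β-ketophosphonate F6; HWE olefination of F6 with lactol 7 (LiCl, DBU, MeCN) gives the exocyclic enone F7; conjugate reduction with [(Ph3P)CuH]6 gives the saturated ketone F8; Bu4NF removes the silyl groups and equilibrates C11, coming back at 18.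

Further compounds

F1 | step 14 | C3 organomercuric chloride of the closed ring-A oxepane (C3 epimers) | O[C@]1(C)CC[C@@H]2OC(C)(C)C([Hg]Cl)CC[C@@]2(C)[C@@H]1CC[C@H]1[C@]2(C)CC[C@H](O)C(C)(C)O[C@H]2CC[C@]1(C)O
F2 | step 14 | C3-epimeric mixture of the bis-oxepane tetraol | O[C@]1(C)CC[C@@H]2OC(C)(C)C(O)CC[C@@]2(C)[C@@H]1CC[C@H]1[C@]2(C)CC[C@H](O)C(C)(C)O[C@H]2CC[C@]1(C)O
F3 | step 4 | (3E,7S,8S,11S)-7,8:11,12-diepoxy-4,8,12-trimethyltridec-3-enoic acid | OC(=O)C/C=C(\C)CC[C@@H]1O[C@@]1(C)CC[C@@H]1OC1(C)C
F4 | step 4 | right-half tricyclic hydroxy lactone (free C3'–OH) | O=C1C[C@H]2[C@]3(C)CC[C@H](O)C(C)(C)O[C@H]3CC[C@]2(C)O1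
F5 | step 11 | triethylsilyl enol ether of β-ketophosphonate 13 | COP(=O)(OC)C=C(O[Si](CC)(CC)CC)CC[C@@H]1O[C@@]1(C)CCC=C(C)C
F6 | step 11 | cyclic β-ketophosphonate (ring B closed, C7–OSiEt3, phosphonate on C11) | COP(=O)(OC)C1C(=O)CC[C@H](O[Si](CC)(CC)CC)[C@@]1(C)CCC=C(C)C
F7 | step 11 | exocyclic C11=C12 enone coupled to the right half | O=C1CC[C@H](O[Si](CC)(CC)CC)[C@@](C)(CCC=C(C)C)C1=CC[C@H]1[C@]2(C)CC[C@H](O[Si](CC)(CC)CC)C(C)(C)O[C@H]2CC[C@]1(C)O
F8 | step 11 | bis(triethylsilyl) ether of ketone triol 18 (on O7 and O3') | O=C1CC[C@H](O[Si](CC)(CC)CC)[C@@](C)(CCC=C(C)C)[C@@H]1CC[C@H]1[C@]2(C)CC[C@H](O[Si](CC)(CC)CC)C(C)(C)O[C@H]2CC[C@]1(C)O
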